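**Plan**

- Ring A is numbered C1 (bears the hexanoyl group), C2, C3 (quaternary: CH3 and prenyl), C4, C5 (bears the CH2 bridge) and C6 (ring C=O). C3 carries the two carbonyl-level ring carbons C2 and C4, so it is a 2-methyl-2-prenylmalonaldehyde-level carbon that is stereogenic only because its two arms differ; a 1,2-shift in a 2,3-epoxy silyl ether delivers exactly such a carbon with one aldehyde arm and one siloxymethyl arm.
- Retrosynthetic cuts: (a) the C5–CH2 bond to ring B (enol plus ring B quinone methide); (b) the C1–C6 bond of ring A (Claisen); (c) the C1–C2 and C4–C5 bonds (aldol/oxidation with heptan-2-one and with methyl acetate); (d) the C2–C3 bond (siloxymethyl shift of the epoxy silyl ether); (e) the epoxide, the E alkene and the skipped enyne.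
- Forward order: the chain is built around the quaternary carbon, aldehyde arm first (C4–C5–C6), then the unmasked silyl arm (C2–C1–hexanoyl). Ring A closes last in the chain by Claisen condensation. Ring B, aromatic throughout and made from benzene-1,3,5-triol, is joined through the CH2 bridge in the final step.
- Stereochemistry: the single stereocentre comes from Sharpless epoxidation of the E allylic alcohol with D-(−)-diethyl tartrate and is written into the quaternary carbon, with inversion, by the stereospecific 1,2-shift. The aldehyde carbon becomes C4 and the siloxymethyl carbon C2, and the two arms are never made equivalent afterwards.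

Key step: step 6

Remark: ring A and the open-chain polyketo compounds are written as single tautomers; the descriptor of the quaternary carbon refers to the tautomer drawn.

**Route**

Step 1
Reactants: 1 ethynyltrimethylsilane; 2 1-bromo-3-methylbut-2-ene
Product: 4 trimethyl(5-methylhex-4-en-1-yn-1-yl)silane, via bromo[(trimethylsilyl)ethynyl]magnesium 3 (not isolated)
Conditions: EtMgBr, THF, 0 °C to 40 °C; then CuBr·SMe2 (5 mol%), 2, 0 °C to 45 °C
Reagents that add atoms: none
Why: CuBr·SMe2-catalysed allylation of an alkynylmagnesium bromide (alkynyl Grignard cross-coupling) should take place at the unhindered CH2 terminus of the prenyl bromide, the C-silyl group preventing double alkylation and isomerisation of the skipped enyne.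

Step 2
Reactants: 4 trimethyl(5-methylhex-4-en-1-yn-1-yl)silane
Product: 5 5-methylhex-4-en-1-yne
Conditions: K2CO3 (cat.), MeOH, rt; pentane extraction, used as a concentrated solution
Reagents that add atoms: none
Why: Methanolysis of the alkynyl C–Si bond (protodesilylation) is specific for silanes on sp carbon and mild enough not to isomerise the skipped enyne.

Step 3
Reactants: 5 5-methylhex-4-en-1-yne
Product: 7 (2E)-3,6-dimethylhepta-2,5-dien-1-ol, via [(1E)-2,5-dimethylhexa-1,4-dien-1-yl]dimethylalumane 6 (not isolated)
Conditions: AlMe3 (2.5 equiv), Cp2ZrCl2 (0.25 equiv), CH2Cl2, 0 °C to rt; then (CH2O)n, 0 °C to rt; aqueous work-up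
Reagents that add atoms: trimethylaluminium, C[Al](C)C; formaldehyde (as paraformaldehyde), C=O
Why: Cp2ZrCl2-catalysed methylalumination (Negishi carboalumination) adds CH3 and Al syn across the terminal alkyne with Al on the terminal carbon, and the alkenyl–Al bond then adds to formaldehyde with retention, which fixes the E geometry of the trisubstituted allylic alcohol.

Step 4
Reactants: 7 (2E)-3,6-dimethylhepta-2,5-dien-1-ol
Product: 8 [(2R,3R)-3-methyl-3-(3-methylbut-2-en-1-yl)oxiran-2-yl]methanol
Conditions: Ti(O-i-Pr)4 (10 mol%), D-(−)-diethyl tartrate (12 mol%), t-BuOOH (anhydrous), 4 Å molecular sieves, CH2Cl2, −20 °C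
Reagents that add atoms: tert-butyl hydroperoxide, CC(C)(C)OO
Why: Katsuki–Sharpless asymmetric epoxidation, in which the Ti(O-i-Pr)4/D-(−)-diethyl tartrate complex delivers oxygen to the alkene face that gives the (2R,3R)-epoxide of an E 3,3-disubstituted allylic alcohol (both stereocentres set by the tartrate), while the remote alkene, which has no coordinating hydroxyl, is left alone.

Step 5
Reactants: 8 [(2R,3R)-3-methyl-3-(3-methylbut-2-en-1-yl)oxiran-2-yl]methanol
Product: 9 tert-butyl(dimethyl){[(2R,3R)-3-methyl-3-(3-methylbut-2-en-1-yl)oxiran-2-yl]methoxy}silane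
Conditions: TBSCl, imidazole, DMF, 0 °C to rt
Reagents that add atoms: tert-butyl(chloro)dimethylsilane, CC(C)(C)[Si](C)(C)Cl
Why: Standard silylation of a primary alcohol; the epoxide is inert to these conditions and neither stereocentre is touched.

Step 6
Reactants: 9 tert-butyl(dimethyl){[(2R,3R)-3-methyl-3-(3-methylbut-2-en-1-yl)oxiran-2-yl]methoxy}silane
Product: 10 (2R)-2-({[tert-butyl(dimethyl)silyl]oxy}methyl)-2,5-dimethylhex-4-enal
Conditions: MeAl(OAr)2 (2 equiv; Ar = 4-bromo-2,6-di-tert-butylphenyl; made from AlMe3 and 2 ArOH in CH2Cl2 at rt), CH2Cl2, −78 °C; aqueous work-up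
Reagents that add atoms: none
Why: MeAl(OAr)2, a bulky and strongly oxophilic Lewis acid, binds the epoxide oxygen (the hindered silyl ether oxygen does not chelate), and the C–O bond at the tertiary carbon lengthens towards a tertiary cation. As it breaks, the siloxymethyl carbon on the neighbouring epoxide carbon shifts to the rear face of that tertiary carbon and the remaining C–O bond becomes the aldehyde carbonyl; this is a semipinacol rearrangement (epoxide-to-carbonyl 1,2-shift), the closest known reaction type being the rearrangement of 2,3-epoxy silyl ethers to β-siloxy aldehydes with methylaluminium bis(aryloxide) promoters. No ring is closed: the step forms one skeletal C–C bond (C2–C3 of ring A) and the quaternary carbon. The new stereocentre is controlled by the epoxide configuration from step 4 alone, since the shift is stereospecific and occurs with inversion at the tertiary carbon, so the (2R,3R)-epoxide gives the (R)-aldehyde, in which the aldehyde carbon is the future C4 and the siloxymethyl carbon the future C2. The step needs opening at the tertiary and not the secondary epoxide carbon, migration of CH2OSi in preference to hydride, and no capture of the cation by the prenyl alkene. The trisubstituted epoxide secures the first, the bulky aluminium aryloxide with the electron-rich siloxymethyl group the second (aldehyde and not ketone is the documented outcome for such substrates), and the third follows because the homoallylic alkene could only close a three- or four-membered ring and the reaction is run at −78 °C.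

Step 7
Reactants: 10 (2R)-2-({[tert-butyl(dimethyl)silyl]oxy}methyl)-2,5-dimethylhex-4-enal
Product: 11 methyl (3RS,4R)-4-({[tert-butyl(dimethyl)silyl]oxy}methyl)-3-hydroxy-4,7-dimethyloct-6-enoate
Conditions: LiN(i-Pr)2, MeOAc, THF, −78 °C; then 10, −78 °C; AcOH quench
Reagents that add atoms: methyl acetate, COC(C)=O
Why: Aldol addition of the lithium enolate of methyl acetate to a non-enolisable α-quaternary aldehyde builds C4–C5–C6; the new carbinol centre forms without control, which does not matter because it is oxidised in step 9, and the quaternary centre cannot epimerise.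

Step 8
Reactants: 11 methyl (3RS,4R)-4-({[tert-butyl(dimethyl)silyl]oxy}methyl)-3-hydroxy-4,7-dimethyloct-6-enoate
Product: 12 methyl (3RS,4R)-3-hydroxy-4-(hydroxymethyl)-4,7-dimethyloct-6-enoate
Conditions: HF·pyridine, pyridine, THF, 0 °C to rt; used at once
Reagents that add atoms: none
Why: Fluoride-mediated cleavage of the primary silyl ether under buffered, non-basic conditions avoids retro-aldol cleavage and base-induced δ-lactonisation of the hydroxy ester, and the diol is oxidised without storage.

Step 9
Reactants: 12 methyl (3RS,4R)-3-hydroxy-4-(hydroxymethyl)-4,7-dimethyloct-6-enoate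
Product: 13 methyl (4R)-4-formyl-4,7-dimethyl-3-oxooct-6-enoate
Conditions: Dess–Martin periodinane (2.6 equiv), CH2Cl2, 0 °C to rt
Reagents that add atoms: none
Why: Dess–Martin oxidation takes the primary alcohol to the aldehyde and the secondary alcohol to the ketone in one operation under neutral conditions that tolerate the prenyl alkene and do not cleave the non-enolisable β-keto aldehyde.

Step 10
Reactants: 13 methyl (4R)-4-formyl-4,7-dimethyl-3-oxooct-6-enoate; 14 heptan-2-one
Product: 16 methyl (4R,5RS)-5-hydroxy-4-methyl-4-(3-methylbut-2-en-1-yl)-3,7-dioxododecanoate, via dicyclohexyl(hept-1-en-2-yloxy)borane 15 (not isolated)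
Conditions: (c-Hex)2BCl, Et3N, 14 (3 equiv), Et2O, 0 °C; then 13, −78 °C to −20 °C; MeOH, pH 7 buffer, H2O2, 0 °C
Reagents that add atoms: none
Why: Boron-mediated aldol addition of a methyl ketone: (c-Hex)2BCl/Et3N enolises heptan-2-one on the methyl side and the enolate adds to the aldehyde (far more electrophilic than the hindered ketone) without strong base, so deformylation is avoided and the excess enolate covers any loss by proton exchange with the β-keto ester; the new carbinol centre is uncontrolled and is removed in step 11.

Step 11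
Reactants: 16 methyl (4R,5RS)-5-hydroxy-4-methyl-4-(3-methylbut-2-en-1-yl)-3,7-dioxododecanoate
Product: 17 methyl (4R)-4-methyl-4-(3-methylbut-2-en-1-yl)-3,5,7-trioxododecanoate
Conditions: Dess–Martin periodinane (1.3 equiv), CH2Cl2, 0 °C to rt
Reagents that add atoms: none
Why: Dess–Martin oxidation of a β-hydroxy ketone to the 1,3-diketone with a small excess of reagent at low temperature converges both epimers and removes the δ-hydroxy ester before it can lactonise.

Step 12
Reactants: 17 methyl (4R)-4-methyl-4-(3-methylbut-2-en-1-yl)-3,5,7-trioxododecanoate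
Product: 18 (4S)-2-hexanoyl-3,5-dihydroxy-4-methyl-4-(3-methylbut-2-en-1-yl)cyclohexa-2,5-dien-1-one
Conditions: NaOMe (2.2 equiv), MeOH, 0 °C to 50 °C; then 1 M HCl
Reagents that add atoms: none
Why: Intramolecular Claisen (Dieckmann-type) condensation closes ring A by 6-exo-trig attack of the more acidic 1,3-diketone carbon (ring A C1) on the ester carbonyl (ring A C6), the pattern known for 3,5,7-trioxo esters in strong base; the doubly stabilised product anion is the thermodynamic sink, O-acylated products are reopened by methoxide, and the quaternary stereocentre is not involved.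

Step 13
Reactants: 19 benzene-1,3,5-triol
Product: 20 1-(2,4,6-trihydroxyphenyl)hexan-1-one
Conditions: hexanoyl chloride, AlCl3 (3 equiv), PhNO2, rt to 60 °C; then ice/HCl
Reagents that add atoms: hexanoyl chloride, CCCCCC(=O)Cl
Why: Friedel–Crafts acylation of the highly activated triol stops at monoacylation because the acyl group deactivates the ring towards a second substitution.

Step 14
Reactants: 20 1-(2,4,6-trihydroxyphenyl)hexan-1-one
Product: 21 1-(2,6-dihydroxy-4-methoxyphenyl)hexan-1-one
Conditions: Me2SO4 (1.0 equiv), K2CO3 (1.0 equiv), acetone, rt to 56 °C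
Reagents that add atoms: dimethyl sulfate, COS(=O)(=O)OC
Why: Williamson-type O-methylation with one equivalent of reagent should select the 4-hydroxyl, which is the most acidic and is not hydrogen-bonded to the ketone, giving the symmetrical monomethyl ether.

Step 15
Reactants: 21 1-(2,6-dihydroxy-4-methoxyphenyl)hexan-1-one
Product: 22 1-{3-[(dimethylamino)methyl]-2,6-dihydroxy-4-methoxyphenyl}hexan-1-one
Conditions: CH2=NMe2+ I− (1.0 equiv), K2CO3, MeCN, 0 °C to rt
Reagents that add atoms: N,N-dimethylmethaniminium iodide, C=[N+](C)C.[I-]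
Why: Mannich aminomethylation with a preformed iminium salt occurs at one of the two equivalent, strongly activated ring positions (ortho to OH and OMe, para to OH), and one equivalent of the salt limits double substitution.

Step 16
Reactants: 18 (4S)-2-hexanoyl-3,5-dihydroxy-4-methyl-4-(3-methylbut-2-en-1-yl)cyclohexa-2,5-dien-1-one; 22 1-{3-[(dimethylamino)methyl]-2,6-dihydroxy-4-methoxyphenyl}hexan-1-one
Product: 24 (4S)-2-hexanoyl-6-[(3-hexanoyl-2,4-dihydroxy-6-methoxyphenyl)methyl]-3,5-dihydroxy-4-methyl-4-(3-methylbut-2-en-1-yl)cyclohexa-2,5-dien-1-one, via ring B ortho-quinone methide 23 (not isolated)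
Conditions: 18 (1.0 equiv), 22 (1.2 equiv), 1,4-dioxane, 90 °C, argon
Reagents that add atoms: none
Why: Thermal loss of dimethylamine from the ortho-hydroxybenzylamine, assisted by protonation from the acidic trione, gives the ring B ortho-quinone methide, which is captured at carbon by the enol of ring A (Michael-type C-benzylation of a cyclic 1,3-dicarbonyl, the usual way to methylene-bridged acylphloroglucinol dimers); C5 is the only nucleophilic carbon of 18 and the quaternary stereocentre is untouched.

**Compound list**

1 | ethynyltrimethylsilane | C#C[Si](C)(C)C | starting material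
2 | 1-bromo-3-methylbut-2-ene | CC(C)=CCBr | starting material
3 | bromo[(trimethylsilyl)ethynyl]magnesium | C[Si](C)(C)C#C[Mg]Br | intermediate
4 | trimethyl(5-methylhex-4-en-1-yn-1-yl)silane | CC(C)=CCC#C[Si](C)(C)C | intermediate
5 | 5-methylhex-4-en-1-yne | CC(C)=CCC#C | intermediate
6 | [(1E)-2,5-dimethylhexa-1,4-dien-1-yl]dimethylalumane | C[Al](C)/C=C(\C)CC=C(C)C | intermediate
7 | (2E)-3,6-dimethylhepta-2,5-dien-1-ol | OC/C=C(\C)CC=C(C)C | intermediate
8 | [(2R,3R)-3-methyl-3-(3-methylbut-2-en-1-yl)oxiran-2-yl]methanol | OC[C@H]1O[C@]1(C)CC=C(C)C | intermediate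
9 | tert-butyl(dimethyl){[(2R,3R)-3-methyl-3-(3-methylbut-2-en-1-yl)oxiran-2-yl]methoxy}silane | CC(C)(C)[Si](C)(C)OC[C@H]1O[C@]1(C)CC=C(C)C | intermediate
10 | (2R)-2-({[tert-butyl(dimethyl)silyl]oxy}methyl)-2,5-dimethylhex-4-enal | CC(C)(C)[Si](C)(C)OC[C@@](C)(CC=C(C)C)C=O | intermediate
11 | methyl (3RS,4R)-4-({[tert-butyl(dimethyl)silyl]oxy}methyl)-3-hydroxy-4,7-dimethyloct-6-enoate | COC(=O)CC(O)[C@@](C)(CO[Si](C)(C)C(C)(C)C)CC=C(C)C | intermediate
12 | methyl (3RS,4R)-3-hydroxy-4-(hydroxymethyl)-4,7-dimethyloct-6-enoate | COC(=O)CC(O)[C@@](C)(CO)CC=C(C)C | intermediate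
13 | methyl (4R)-4-formyl-4,7-dimethyl-3-oxooct-6-enoate | COC(=O)CC(=O)[C@@](C)(C=O)CC=C(C)C | intermediate
14 | heptan-2-one | CCCCCC(C)=O | starting material
15 | dicyclohexyl(hept-1-en-2-yloxy)borane | C=C(CCCCC)OB(C1CCCCC1)C1CCCCC1 | intermediate
16 | methyl (4R,5RS)-5-hydroxy-4-methyl-4-(3-methylbut-2-en-1-yl)-3,7-dioxododecanoate | COC(=O)CC(=O)[C@](C)(CC=C(C)C)C(O)CC(=O)CCCCC | intermediate
17 | methyl (4R)-4-methyl-4-(3-methylbut-2-en-1-yl)-3,5,7-trioxododecanoate | COC(=O)CC(=O)[C@](C)(CC=C(C)C)C(=O)CC(=O)CCCCC | intermediate
18 | (4S)-2-hexanoyl-3,5-dihydroxy-4-methyl-4-(3-methylbut-2-en-1-yl)cyclohexa-2,5-dien-1-one | CCCCCC(=O)C1=C(O)[C@@](C)(CC=C(C)C)C(O)=CC1=O | intermediate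
19 | benzene-1,3,5-triol | Oc1cc(O)cc(O)c1 | starting material
20 | 1-(2,4,6-trihydroxyphenyl)hexan-1-one | CCCCCC(=O)c1c(O)cc(O)cc1O | intermediate
21 | 1-(2,6-dihydroxy-4-methoxyphenyl)hexan-1-one | CCCCCC(=O)c1c(O)cc(OC)cc1O | intermediate
22 | 1-{3-[(dimethylamino)methyl]-2,6-dihydroxy-4-methoxyphenyl}hexan-1-one | CCCCCC(=O)c1c(O)cc(OC)c(CN(C)C)c1O | intermediate
23 | 2-hexanoyl-3-hydroxy-5-methoxy-6-methylidenecyclohexa-2,4-dien-1-one | C=C1C(=O)C(C(=O)CCCCC)=C(O)C=C1OC | intermediate
24 | (4S)-2-hexanoyl-6-[(3-hexanoyl-2,4-dihydroxy-6-methoxyphenyl)methyl]-3,5-dihydroxy-4-methyl-4-(3-methylbut-2-en-1-yl)cyclohexa-2,5-dien-1-one | CCCCCC(=O)C1=C(O)[C@@](C)(CC=C(C)C)C(O)=C(Cc2c(OC)cc(O)c(C(=O)CCCCC)c2O)C1=O | target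

**Step count and risks**

Total step count: 16. Longest linear sequence: 13 (steps 1 to 12, then step 16).

Steps most likely to fail:

1. Step 12. The ring closure may take the aldol course instead (the β-keto ester carbon adding to the hexanoyl carbonyl, followed by dehydration), or methoxide may cleave the non-enolisable 1,3-diketone around the quaternary carbon. The fallback changes the acyl donor to a thioester, so that closure is driven by thiophilic activation of that one carbonyl under near-neutral conditions and not by enolate concentration. It sets out from aldehyde 10 and comes back at 18. Addition of the lithium enolate of S-tert-butyl ethanethioate to 10 should give S-tert-butyl (3RS,4R)-4-({[tert-butyl(dimethyl)silyl]oxy}methyl)-3-hydroxy-4,7-dimethyloct-6-enethioate F1. Desilylation as in step 8 leads to S-tert-butyl (3RS,4R)-3-hydroxy-4-(hydroxymethyl)-4,7-dimethyloct-6-enethioate F2, and double oxidation as in step 9 to S-tert-butyl (4R)-4-formyl-4,7-dimethyl-3-oxooct-6-enethioate F3. The boron aldol of step 10 with enolate 15 (non-oxidative work-up) gives S-tert-butyl (4R,5RS)-5-hydroxy-4-methyl-4-(3-methylbut-2-en-1-yl)-3,7-dioxododecanethioate F4, and oxidation as in step 11 gives S-tert-butyl (4R)-4-methyl-4-(3-methylbut-2-en-1-yl)-3,5,7-trioxododecanethioate F5. Treatment of F5 with AgO2CCF3 and Et3N in THF at rt should then acylate the enolised 1,3-diketone carbon and deliver 18.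

2. Step 16. The quinone methide may be consumed by its own precursor, ring A may be benzylated a second time, or exchange of the methylene unit may scramble the two partners into symmetrical dimers. The fallback replaces quinone methide capture by a reductive alkylation. It sets out from 21 (with 18) and comes back at 24. Vilsmeier–Haack formylation of 21 (POCl3, DMF, then aqueous NaOAc) should give 3-hexanoyl-2,4-dihydroxy-6-methoxybenzaldehyde F6. Knoevenagel condensation of F6 with trione 18 (L-proline cat., CH2Cl2/EtOH, rt) in the presence of diethyl 2,6-dimethyl-1,4-dihydropyridine-3,5-dicarboxylate forms (4R)-2-hexanoyl-6-[(3-hexanoyl-2,4-dihydroxy-6-methoxyphenyl)methylidene]-3-hydroxy-4-methyl-4-(3-methylbut-2-en-1-yl)cyclohex-2-ene-1,5-dione F7, which is reduced in the same flask by hydride transfer from the dihydropyridine to give 24.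

3. Step 10. The α-quaternary β-keto aldehyde may lose its formyl group, or proton transfer from the acidic β-keto ester may quench the enolate and leave the hindered aldehyde unreacted. The fallback reorders the oxidation levels so that the C–C bond is made on a hydroxy aldehyde that has neither of these liabilities. It sets out from diol 12 and comes back at 17. Oxidation of 12 with TEMPO (cat.) and PhI(OAc)2 in CH2Cl2 should affect only the primary alcohol and give methyl (3RS,4S)-4-formyl-3-hydroxy-4,7-dimethyloct-6-enoate F8. Addition of an excess of the lithium enolate of heptan-2-one (LiN(i-Pr)2, THF, −78 °C) gives methyl (4R)-3,5-dihydroxy-4-methyl-4-(3-methylbut-2-en-1-yl)-7-oxododecanoate F9 as a mixture of carbinol epimers, and oxidation of both carbinols with Dess–Martin periodinane returns to 17.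

**Further compounds**

F1 | step 12 | S-tert-butyl (3RS,4R)-4-({[tert-butyl(dimethyl)silyl]oxy}methyl)-3-hydroxy-4,7-dimethyloct-6-enethioate | CC(C)(C)SC(=O)CC(O)[C@@](C)(CO[Si](C)(C)C(C)(C)C)CC=C(C)C
F2 | step 12 | S-tert-butyl (3RS,4R)-3-hydroxy-4-(hydroxymethyl)-4,7-dimethyloct-6-enethioate | CC(C)(C)SC(=O)CC(O)[C@@](C)(CO)CC=C(C)C
F3 | step 12 | S-tert-butyl (4R)-4-formyl-4,7-dimethyl-3-oxooct-6-enethioate | CC(C)(C)SC(=O)CC(=O)[C@@](C)(C=O)CC=C(C)C
F4 | step 12 | S-tert-butyl (4R,5RS)-5-hydroxy-4-methyl-4-(3-methylbut-2-en-1-yl)-3,7-dioxododecanethioate | CC(C)(C)SC(=O)CC(=O)[C@](C)(CC=C(C)C)C(O)CC(=O)CCCCC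
F5 | step 12 | S-tert-butyl (4R)-4-methyl-4-(3-methylbut-2-en-1-yl)-3,5,7-trioxododecanethioate | CC(C)(C)SC(=O)CC(=O)[C@](C)(CC=C(C)C)C(=O)CC(=O)CCCCC
F6 | step 16 | 3-hexanoyl-2,4-dihydroxy-6-methoxybenzaldehyde | CCCCCC(=O)c1c(O)cc(OC)c(C=O)c1O
F7 | step 16 | (4R)-2-hexanoyl-6-[(3-hexanoyl-2,4-dihydroxy-6-methoxyphenyl)methylidene]-3-hydroxy-4-methyl-4-(3-methylbut-2-en-1-yl)cyclohex-2-ene-1,5-dione | CCCCCC(=O)C1=C(O)[C@@](C)(CC=C(C)C)C(=O)C(=Cc2c(OC)cc(O)c(C(=O)CCCCC)c2O)C1=O
F8 | step 10 | methyl (3RS,4S)-4-formyl-3-hydroxy-4,7-dimethyloct-6-enoate | COC(=O)CC(O)[C@@](C)(C=O)CC=C(C)C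
F9 | step 10 | methyl (4R)-3,5-dihydroxy-4-methyl-4-(3-methylbut-2-en-1-yl)-7-oxododecanoate | COC(=O)CC(O)[C@](C)(CC=C(C)C)C(O)CC(=O)CCCCC
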